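**Retrosynthetic overview**
- The C6–prenyl bond is cut last: directed lithiation between two MOM ethers of the (R)-flavan. Prenyl goes in after ring closure because it would not survive the acid used there.
- The C2–O1 bond is the key disconnection: enantioselective intramolecular hydroalkoxylation of an achiral 2-cinnamylphloroglucinol closes the pyran ring (ring C) and sets C2. The two ortho OH groups are equivalent, so only one flavan constitution can form.
- The C4–C4a bond comes from dehydrative Friedel–Crafts allylation of phloroglucinol with an aryl vinyl carbinol, itself made from 3,5-dimethoxybenzaldehyde and vinylmagnesium bromide.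
- Rings A and B are bought as arenes; the pyran ring is the only ring formed.

Assumption: the target is 2R (read from the SMILES). The sense of induction of the new catalyst cannot be predicted, so the antipode that gives 2R is used. Both forms are made the same way, each from one enantiomer of BINOL.

**Step 1**
Reactants: 1 3,5-dimethoxybenzaldehyde
Product: 2 rac-1-(3,5-dimethoxyphenyl)prop-2-en-1-ol
Conditions: CH2=CHMgBr (1.2 equiv), THF, 0 °C; then H2O/aq NH4Cl
Reagents that add atoms: vinylmagnesium bromide, C=C[Mg]Br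
Why: Grignard 1,2-addition to a non-enolisable aldehyde; the carbinol centre is racemic and is erased when the alcohol ionises in step 2.

**Step 2**
Reactants: 2 rac-1-(3,5-dimethoxyphenyl)prop-2-en-1-ol; 3 phloroglucinol (benzene-1,3,5-triol, 4 equiv)
Product: 4 2-[(2E)-3-(3,5-dimethoxyphenyl)prop-2-en-1-yl]benzene-1,3,5-triol
Conditions: p-TsOH·H2O (5 mol %), 1,4-dioxane, 40 °C, slow addition of 2, Ar
Reagents that add atoms: none
Why: Dehydrative Friedel–Crafts allylation in which the hydroxyl of 2 leaves as water to give the 1-arylallyl cation, and excess phloroglucinol attacks the unhindered CH2 terminus to give the conjugated E-styrene, while this mild acid cannot protonate the product alkene, so no racemic ring closure occurs.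

**Step 3**
Reactants: 4 2-[(2E)-3-(3,5-dimethoxyphenyl)prop-2-en-1-yl]benzene-1,3,5-triol
Product: 5 (2R)-2-(3,5-dimethoxyphenyl)-3,4-dihydro-2H-chromene-5,7-diol
Conditions: IDPi acid HN[P(=NSO2CF3)(O2Ar*)]2 (Ar*O2 = 3,3′-bis[3,5-bis(trifluoromethyl)phenyl]-1,1′-binaphthalene-2,2′-diolate; 5 mol %, enantiomer as required for 2R), CHCl3/HFIP 10:1, 0.05 mol/L, 5 Å sieves, 40 °C
Reagents that add atoms: none
Why: Proposed new method: the confined, strongly acidic chiral imidodiphosphorimidate protonates the β-alkylstyrene at C3 while its anion holds the ortho phenol by hydrogen bonding, so the benzylic carbon C2 is captured by oxygen in a concerted-asynchronous 6-endo (Markovnikov) closure on one alkene face inside the chiral pocket, which sets C2 as R by catalyst control; the substrate's symmetry excludes regioisomers, and the meta-dimethoxyphenyl group stabilises a C2 cation too little for the product to re-ionise and racemise; the closest known reaction types are the asymmetric intramolecular hydroalkoxylation of unactivated alkenols by confined Brønsted acids (5-exo, giving tetrahydrofurans) and the racemic acid-catalysed cyclisation of 2-cinnamylphenols to flavans.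

**Step 4**
Reactants: 5 (2R)-2-(3,5-dimethoxyphenyl)-3,4-dihydro-2H-chromene-5,7-diol
Product: 6 (2R)-2-(3,5-dimethoxyphenyl)-5,7-bis(methoxymethoxy)-3,4-dihydro-2H-chromene
Conditions: MOMCl (3 equiv), i-Pr2NEt (4 equiv), CH2Cl2, 0 °C → rt
Reagents that add atoms: chloromethyl methyl ether (MOMCl), COCCl
Why: Base-mediated O-alkylation of both phenols to MOM acetals, which leaves the flavan ether, the methyl ethers and C2 untouched and installs two strong ortho-directing groups.

**Step 5**
Reactants: 6 (2R)-2-(3,5-dimethoxyphenyl)-5,7-bis(methoxymethoxy)-3,4-dihydro-2H-chromene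
Product: 8 (2R)-2-(3,5-dimethoxyphenyl)-5,7-bis(methoxymethoxy)-6-(3-methylbut-2-en-1-yl)-3,4-dihydro-2H-chromene, via C6-aryllithium 7 (not isolated)
Conditions: n-BuLi (1.1 equiv), THF, −20 °C, 1 h; then CuBr·SMe2 (10 mol %), prenyl bromide (1.5 equiv), −78 °C → rt
Reagents that add atoms: prenyl bromide (1-bromo-3-methylbut-2-ene), CC(C)=CCBr
Why: Directed ortho-metalation, in which C6–H between two chelating OMOM groups is lithiated faster than C8–H (one OMOM and the ring oxygen) or the ring B C4′–H (two weaker OMe directors), followed by copper-catalysed SN2 allylation that gives the linear prenyl group; C2–H is not removed, so the configuration is kept.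

**Step 6**
Reactants: 8 (2R)-2-(3,5-dimethoxyphenyl)-5,7-bis(methoxymethoxy)-6-(3-methylbut-2-en-1-yl)-3,4-dihydro-2H-chromene
Product: 9 (2R)-2-(3,5-dimethoxyphenyl)-6-(3-methylbut-2-en-1-yl)-3,4-dihydro-2H-chromene-5,7-diol
Conditions: aq HCl (2 N), MeOH, 40 °C, monitored closely
Reagents that add atoms: none
Why: Acid-catalysed methanolysis of the two MOM acetals under conditions mild enough that the prenyl alkene does not cyclise onto the neighbouring phenols and the non-activated benzylic C2–O bond does not ionise, so C2 stays R.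

**Compound list**
1 | 3,5-dimethoxybenzaldehyde | COc1cc(OC)cc(C=O)c1 | starting material
2 | rac-1-(3,5-dimethoxyphenyl)prop-2-en-1-ol | C=CC(O)c1cc(OC)cc(OC)c1 | intermediate
3 | phloroglucinol (benzene-1,3,5-triol) | Oc1cc(O)cc(O)c1 | starting material
4 | 2-[(2E)-3-(3,5-dimethoxyphenyl)prop-2-en-1-yl]benzene-1,3,5-triol | COc1cc(OC)cc(/C=C/Cc2c(O)cc(O)cc2O)c1 | intermediate
5 | (2R)-2-(3,5-dimethoxyphenyl)-3,4-dihydro-2H-chromene-5,7-diol | COc1cc(OC)cc([C@H]2CCc3c(O)cc(O)cc3O2)c1 | intermediate
6 | (2R)-2-(3,5-dimethoxyphenyl)-5,7-bis(methoxymethoxy)-3,4-dihydro-2H-chromene | COc1cc(OC)cc([C@H]2CCc3c(OCOC)cc(OCOC)cc3O2)c1 | intermediate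
7 | [(2R)-2-(3,5-dimethoxyphenyl)-5,7-bis(methoxymethoxy)-3,4-dihydro-2H-chromen-6-yl]lithium | COc1cc(OC)cc([C@H]2CCc3c(OCOC)c([Li])c(OCOC)cc3O2)c1 | intermediate
8 | (2R)-2-(3,5-dimethoxyphenyl)-5,7-bis(methoxymethoxy)-6-(3-methylbut-2-en-1-yl)-3,4-dihydro-2H-chromene | COc1cc(OC)cc([C@H]2CCc3c(OCOC)c(CC=C(C)C)c(OCOC)cc3O2)c1 | intermediate
9 | (2R)-2-(3,5-dimethoxyphenyl)-6-(3-methylbut-2-en-1-yl)-3,4-dihydro-2H-chromene-5,7-diol | COc1cc(OC)cc([C@H]2CCc3c(cc(O)c(CC=C(C)C)c3O)O2)c1 | target

**Totals**
Total step count: 6. Longest linear sequence: 6 steps (from 1; phloroglucinol 3 enters at step 2).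

**Three steps most likely to fail**

Step 3 (the new hydroalkoxylation). The risks are low alkene reactivity (the meta-dimethoxy aryl group does not help cation formation), the basic phloroglucinol ring tying up the acid, poor solubility of the triol, and modest ee. The fallback uses known chemistry, sets out from 2 and comes back at 5. Alcohol 2 is oxidised with MnO2 (CH2Cl2, rt) to 1-(3,5-dimethoxyphenyl)prop-2-en-1-one F1. Acid-catalysed conjugate Friedel–Crafts addition of excess phloroglucinol 3 (p-TsOH·H2O cat., MeCN, rt) gives 1-(3,5-dimethoxyphenyl)-3-(2,4,6-trihydroxyphenyl)propan-1-one F2. Asymmetric transfer hydrogenation with RuCl(p-cymene)[(S,S)-TsDPEN] in HCO2H/Et3N gives (1S)-1-(3,5-dimethoxyphenyl)-3-(2,4,6-trihydroxyphenyl)propan-1-ol F3. Mitsunobu cyclisation (PPh3, DIAD, THF, 0 °C) forms the same C2–O1 bond with inversion and gives (2R)-5.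

Step 5 (regioselective lithiation and prenylation). The risks are competing lithiation at C8 or at ring B C4′ (between the two methoxy groups, a known metalation site), deprotonation at C2, and SN2′ allylation. The fallback avoids organolithium chemistry, sets out from 5 and comes back at 9. The less hindered 7-OH of 5 is silylated (i-Pr3SiCl, imidazole, CH2Cl2, 0 °C) to (2R)-2-(3,5-dimethoxyphenyl)-7-{[tri(propan-2-yl)silyl]oxy}-3,4-dihydro-2H-chromen-5-ol F4. The 5-OH is converted with isobutyl 2-methylbut-3-en-2-yl carbonate and Pd(PPh3)4 (cat., THF) into the 1,1-dimethylallyl ether (2R)-2-(3,5-dimethoxyphenyl)-5-[(2-methylbut-3-en-2-yl)oxy]-7-{[tri(propan-2-yl)silyl]oxy}-3,4-dihydro-2H-chromene F5. Aromatic Claisen rearrangement (PhNEt2, 130 °C) can only reach C6, the single free ortho position of O5, and gives (2R)-2-(3,5-dimethoxyphenyl)-6-(3-methylbut-2-en-1-yl)-7-{[tri(propan-2-yl)silyl]oxy}-3,4-dihydro-2H-chromen-5-ol F6. n-Bu4NF (THF, 0 °C, aqueous work-up) then gives 9.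

Step 6 (acidic MOM removal next to the prenyl group). The risk is acid-catalysed cyclisation of the prenyl alkene onto the 5- or 7-OH to give a dimethylpyran. The fallback keeps acid and prenyl apart, sets out from 6 (through the same lithio species 7) and comes back at 9. Species 7 is quenched with allyl bromide (CuBr·SMe2 cat.) to give (2R)-2-(3,5-dimethoxyphenyl)-5,7-bis(methoxymethoxy)-6-(prop-2-en-1-yl)-3,4-dihydro-2H-chromene F7. The acid-robust allyl group allows MOM cleavage (aq HCl, MeOH, 50 °C) to (2R)-2-(3,5-dimethoxyphenyl)-6-(prop-2-en-1-yl)-3,4-dihydro-2H-chromene-5,7-diol F8. Cross-metathesis with 2-methylbut-2-ene (second-generation Grubbs catalyst RuCl2(=CHPh)(PCy3)(H2IMes), CH2Cl2, 35 °C) then builds the prenyl group under neutral conditions and gives 9.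

**Further compounds**
F1 | step 3 | 1-(3,5-dimethoxyphenyl)prop-2-en-1-one | C=CC(=O)c1cc(OC)cc(OC)c1
F2 | step 3 | 1-(3,5-dimethoxyphenyl)-3-(2,4,6-trihydroxyphenyl)propan-1-one | COc1cc(OC)cc(C(=O)CCc2c(O)cc(O)cc2O)c1
F3 | step 3 | (1S)-1-(3,5-dimethoxyphenyl)-3-(2,4,6-trihydroxyphenyl)propan-1-ol | COc1cc(OC)cc([C@@H](O)CCc2c(O)cc(O)cc2O)c1
F4 | step 5 | (2R)-2-(3,5-dimethoxyphenyl)-7-{[tri(propan-2-yl)silyl]oxy}-3,4-dihydro-2H-chromen-5-ol | COc1cc(OC)cc([C@H]2CCc3c(O)cc(O[Si](C(C)C)(C(C)C)C(C)C)cc3O2)c1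
F5 | step 5 | (2R)-2-(3,5-dimethoxyphenyl)-5-[(2-methylbut-3-en-2-yl)oxy]-7-{[tri(propan-2-yl)silyl]oxy}-3,4-dihydro-2H-chromene | COc1cc(OC)cc([C@H]2CCc3c(OC(C)(C)C=C)cc(O[Si](C(C)C)(C(C)C)C(C)C)cc3O2)c1
F6 | step 5 | (2R)-2-(3,5-dimethoxyphenyl)-6-(3-methylbut-2-en-1-yl)-7-{[tri(propan-2-yl)silyl]oxy}-3,4-dihydro-2H-chromen-5-ol | COc1cc(OC)cc([C@H]2CCc3c(O)c(CC=C(C)C)c(O[Si](C(C)C)(C(C)C)C(C)C)cc3O2)c1
F7 | step 6 | (2R)-2-(3,5-dimethoxyphenyl)-5,7-bis(methoxymethoxy)-6-(prop-2-en-1-yl)-3,4-dihydro-2H-chromene | COc1cc(OC)cc([C@H]2CCc3c(OCOC)c(CC=C)c(OCOC)cc3O2)c1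
F8 | step 6 | (2R)-2-(3,5-dimethoxyphenyl)-6-(prop-2-en-1-yl)-3,4-dihydro-2H-chromene-5,7-diol | COc1cc(OC)cc([C@H]2CCc3c(O)c(CC=C)c(O)cc3O2)c1
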